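**Retrosynthetic overview**
1. 12 ⇒ 8: both dimethylpyran rings are opened together. Forward, one DDQ operation turns the two o-prenylphenol units of the acyclic triphenolic β-diketone 8 into o-quinone methides that close by oxa-6π electrocyclisation (the plant's prenyl → chromene step, done twice, as the last step).
2. 8 ⇒ 2 + 5: the central C–C bond of the 1,3-diketone, by a crossed Claisen condensation without protecting groups.
3. 2 ⇒ 1 by C5 Friedel–Crafts prenylation; 5 ⇒ 3 by ortho C-prenylation of the phenolate.
4. Ring order: both benzene rings are bought; the pyran on the resorcinol half closes first and the pyran on the 4-hydroxybenzoyl half second, in the same flask.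

Assumption: the target has no stereocentre and no stereogenic double bond (it is achiral and is drawn as the diketo tautomer of a keto–enol mixture), so no step has to set configuration.

**Route**

Step 1
Reactants: 1 2,4-dihydroxyacetophenone
Product: 2 1-[2,4-dihydroxy-5-(3-methylbut-2-en-1-yl)phenyl]ethan-1-one
Conditions: 2-methylbut-3-en-2-ol (1.3 equiv), BF3·OEt2 (0.3 equiv), dioxane, rt, 16 h; chromatography
Reagents that add atoms: 2-methylbut-3-en-2-ol, CC(C)(O)C=C
Why: Friedel–Crafts (SEAr) prenylation in which BF3 ionises the tertiary allylic alcohol to the prenyl cation, which attacks the resorcinol ring at the unhindered C5 (ortho to the 4-OH, para to the 2-OH) in preference to C3 flanked by two oxygens, and no stereocentre is formed.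

Step 2
Reactants: 3 methyl 4-hydroxybenzoate
Product: 5 methyl 4-hydroxy-3-(3-methylbut-2-en-1-yl)benzoate, via sodium 4-(methoxycarbonyl)phenolate 4 (not isolated)
Conditions: NaH (1.05 equiv), PhMe, 0 °C → rt; prenyl bromide (1.1 equiv), rt → 60 °C, 24 h; aq. NH4Cl; chromatography
Reagents that add atoms: prenyl bromide (1-bromo-3-methylbut-2-ene), CC(C)=CCBr
Why: ortho C-alkylation of a phenolate, in which the tight, poorly solvated sodium ion pair in toluene reacts with the allylic bromide at the ortho carbon rather than at oxygen and the dienone rearomatises to the 3-prenylphenol (para position blocked by the ester), and no stereocentre is formed.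

Step 3
Reactants: 2 1-[2,4-dihydroxy-5-(3-methylbut-2-en-1-yl)phenyl]ethan-1-one; 5 methyl 4-hydroxy-3-(3-methylbut-2-en-1-yl)benzoate
Product: 8 1-[2,4-dihydroxy-5-(3-methylbut-2-en-1-yl)phenyl]-3-[4-hydroxy-3-(3-methylbut-2-en-1-yl)phenyl]propane-1,3-dione, via trilithium enolate-bisphenolate 6 (not isolated), via lithium ester phenolate 7 (not isolated)
Conditions: 2, LiHMDS (5.5 equiv), THF, −78 → −10 °C, 2 h; then 5 (1.1 equiv) in THF, −78 °C → reflux, 16 h; cold 1 M HCl to pH 5
Reagents that add atoms: none
Why: Proposed new method: a crossed Claisen condensation run on the unprotected partners, in which excess LiHMDS converts 2 into its trilithium enolate-bisphenolate (a strongly nucleophilic carbon centre) that adds at reflux to the methyl ester of 5 (present as its lithium phenolate, deactivated but still an ester), with loss of LiOMe and deprotonation of the β-diketone formed pulling the equilibrium forward; the closest known reaction types are the C-acylation of lithium polyanions of unprotected polyhydroxyacetophenones with aroyl chlorides and the classical Claisen condensation of salicylate esters as their phenolates, and no stereocentre is formed.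

Step 4
Reactants: 8 1-[2,4-dihydroxy-5-(3-methylbut-2-en-1-yl)phenyl]-3-[4-hydroxy-3-(3-methylbut-2-en-1-yl)phenyl]propane-1,3-dione
Product: 12 glyinflanin D [1-(2,2-dimethyl-2H-chromen-6-yl)-3-(7-hydroxy-2,2-dimethyl-2H-chromen-6-yl)propane-1,3-dione], via ring-B o-quinone methide 9 (not isolated), via mono-chromene 10 (not isolated), via ring-A o-quinone methide 11 (not isolated)
Conditions: DDQ (2.2 equiv), PhMe–dioxane 4:1, 80 °C, 1–2 h; filter off the precipitated hydroquinone, NaHCO3 wash
Reagents that add atoms: none
Why: twofold DDQ dehydrogenative cyclisation of o-prenylphenols (hydride abstraction from the benzylic/allylic CH2 gives the o-quinone methide, which closes by oxa-6π electrocyclisation), in which each prenyl group has only one neighbouring hydroxyl so both closures are regiochemically fixed, the chelated 2'-OH has no prenyl partner and stays free, and no stereocentre is formed.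

**Compound list**
1 | 2,4-dihydroxyacetophenone | CC(=O)c1ccc(O)cc1O | starting material
2 | 1-[2,4-dihydroxy-5-(3-methylbut-2-en-1-yl)phenyl]ethan-1-one | CC(=O)c1cc(CC=C(C)C)c(O)cc1O | intermediate
3 | methyl 4-hydroxybenzoate | COC(=O)c1ccc(O)cc1 | starting material
4 | sodium 4-(methoxycarbonyl)phenolate | COC(=O)c1ccc([O-])cc1.[Na+] | intermediate (not isolated)
5 | methyl 4-hydroxy-3-(3-methylbut-2-en-1-yl)benzoate | COC(=O)c1ccc(O)c(CC=C(C)C)c1 | intermediate
6 | trilithium 4-(1-oxidoethenyl)-6-(3-methylbut-2-en-1-yl)benzene-1,3-bis(olate) (enolate-bisphenolate of 2) | [Li+].[Li+].[Li+].C=C([O-])c1cc(CC=C(C)C)c([O-])cc1[O-] | intermediate (not isolated)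
7 | lithium 4-(methoxycarbonyl)-2-(3-methylbut-2-en-1-yl)phenolate (phenolate of 5) | [Li+].COC(=O)c1ccc([O-])c(CC=C(C)C)c1 | intermediate (not isolated)
8 | 1-[2,4-dihydroxy-5-(3-methylbut-2-en-1-yl)phenyl]-3-[4-hydroxy-3-(3-methylbut-2-en-1-yl)phenyl]propane-1,3-dione | CC(C)=CCc1cc(C(=O)CC(=O)c2cc(CC=C(C)C)c(O)cc2O)ccc1O | intermediate
9 | o-quinone methide of the resorcinol ring of 8: 4'-oxo, exocyclic (Z)-5'-(3-methylbut-2-en-1-ylidene), 2'-OH kept, other half unchanged | CC(C)=C/C=C1/C=C(C(=O)CC(=O)c2ccc(O)c(CC=C(C)C)c2)C(O)=CC1=O | intermediate (not isolated)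
10 | 1-(7-hydroxy-2,2-dimethyl-2H-chromen-6-yl)-3-[4-hydroxy-3-(3-methylbut-2-en-1-yl)phenyl]propane-1,3-dione | CC(C)=CCc1cc(C(=O)CC(=O)c2cc3c(cc2O)OC(C)(C)C=C3)ccc1O | intermediate (not isolated)
11 | o-quinone methide of the 4-hydroxybenzoyl ring of 10: 4-oxo, exocyclic (Z)-3-(3-methylbut-2-en-1-ylidene), chromene half unchanged | CC(C)=C/C=C1/C=C(C(=O)CC(=O)c2cc3c(cc2O)OC(C)(C)C=C3)C=CC1=O | intermediate (not isolated)
12 | glyinflanin D, 1-(2,2-dimethyl-2H-chromen-6-yl)-3-(7-hydroxy-2,2-dimethyl-2H-chromen-6-yl)propane-1,3-dione (achiral) | CC1(C)C=Cc2cc(C(=O)CC(=O)c3cc4c(cc3O)OC(C)(C)C=C4)ccc2O1 | target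

**Totals**
Total step count: 4. Longest linear sequence: 3 steps (1 → 2 → 8 → 12, or 3 → 5 → 8 → 12).

**Three steps most likely to fail**

Step 3 (most at risk). The ester of 5 reacts as a phenolate and may be too poor an electrophile, and LiHMDS may attack it on long heating. The fallback sets out from 5 and comes back at 8. Compound 5 is silylated (TBSCl, imidazole, DMF, rt) to methyl 4-[(tert-butyldimethylsilyl)oxy]-3-(3-methylbut-2-en-1-yl)benzoate F1. F1, now a normal ester, is condensed with trianion 6 made from 2 (LiHMDS 4.3 equiv, THF, −78 → 50 °C) to give 1-[2,4-dihydroxy-5-(3-methylbut-2-en-1-yl)phenyl]-3-[4-[(tert-butyldimethylsilyl)oxy]-3-(3-methylbut-2-en-1-yl)phenyl]propane-1,3-dione F2. TBAF buffered with AcOH (THF, 0 °C) then removes the silyl group and delivers 8.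

Step 4. The hydroquinone by-product is acidic and may cyclodehydrate the 2'-hydroxy-β-diketone to a flavone, and DDQ may attack the enolised diketone before both prenyl groups have reacted. The fallback sets out from 2 and 5 and comes back at 12; it closes each pyran ring by the same oxidation before the diketone exists. Compound 2 with DDQ (1.1 equiv, PhMe, 80 °C) gives 1-(7-hydroxy-2,2-dimethyl-2H-chromen-6-yl)ethan-1-one F3. Compound 5 under the same conditions gives methyl 2,2-dimethyl-2H-chromene-6-carboxylate F4. F3 and F4 are then joined by crossed Claisen condensation (LiHMDS 3.2 equiv, THF, −78 °C → reflux; cold dilute HCl) to give 12 directly. Only the chelated hydroxyl is then present during the condensation.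

Step 1. C5 selectivity over C3 and over double prenylation is only moderate, and chroman formation competes. The fallback sets out from 1 and comes back at 2; it places the prenyl group by sigmatropic rearrangement instead of electrophilic substitution. Compound 1 is protected selectively at the non-chelated 4-OH (MOMCl, K2CO3, acetone) to give 1-[2-hydroxy-4-(methoxymethoxy)phenyl]ethan-1-one F5. F5 is O-prenylated at the 2-OH (prenyl bromide, K2CO3, DMF, 60 °C) to give 1-[4-(methoxymethoxy)-2-[(3-methylbut-2-en-1-yl)oxy]phenyl]ethan-1-one F6. Heating F6 in N,N-diethylaniline at 200 °C triggers a para-Claisen–Cope rearrangement that moves the prenyl group, with double allylic inversion, to the carbon para to that oxygen, giving 1-[2-hydroxy-4-(methoxymethoxy)-5-(3-methylbut-2-en-1-yl)phenyl]ethan-1-one F7. HCl in MeOH at rt removes the MOM group and gives 2.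

**Further compounds**
F1 | step 3 | methyl 4-[(tert-butyldimethylsilyl)oxy]-3-(3-methylbut-2-en-1-yl)benzoate | COC(=O)c1ccc(O[Si](C)(C)C(C)(C)C)c(CC=C(C)C)c1
F2 | step 3 | 1-[2,4-dihydroxy-5-(3-methylbut-2-en-1-yl)phenyl]-3-[4-[(tert-butyldimethylsilyl)oxy]-3-(3-methylbut-2-en-1-yl)phenyl]propane-1,3-dione | CC(C)=CCc1cc(C(=O)CC(=O)c2cc(CC=C(C)C)c(O)cc2O)ccc1O[Si](C)(C)C(C)(C)C
F3 | step 4 | 1-(7-hydroxy-2,2-dimethyl-2H-chromen-6-yl)ethan-1-one | CC(=O)c1cc2C=CC(C)(C)Oc2cc1O
F4 | step 4 | methyl 2,2-dimethyl-2H-chromene-6-carboxylate | COC(=O)c1ccc2OC(C)(C)C=Cc2c1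
F5 | step 1 | 1-[2-hydroxy-4-(methoxymethoxy)phenyl]ethan-1-one | CC(=O)c1ccc(OCOC)cc1O
F6 | step 1 | 1-[4-(methoxymethoxy)-2-[(3-methylbut-2-en-1-yl)oxy]phenyl]ethan-1-one | CC(=O)c1ccc(OCOC)cc1OCC=C(C)C
F7 | step 1 | 1-[2-hydroxy-4-(methoxymethoxy)-5-(3-methylbut-2-en-1-yl)phenyl]ethan-1-one | CC(=O)c1cc(CC=C(C)C)c(OCOC)cc1O
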